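(The readings are calculated for an exercise; the scatter is artificial.)

In a one-step world free monomer falls from the first moment, yet the theta run still holds 98.5% at 1.04 d, so something has to form first, and the impurity may be consuming it.

| setting | theta | alpha | flask |
|---|---|---|---|
| free monomer | 0.010 M | 0.010 M | 0.010 M |
| pre-initiator | 0.17 mM | 0.26 mM | 0.12 mM |
| impurity | 76 µM | 76 µM | 76 µM |
| remark | run made earlier | run made earlier |  |
| time |  |  | 10 d |

| run | time / d | monomer in chains / % | free monomer / % |
|---|---|---|---|
| theta | 1.04 | 0.5 | 98.5 |
| theta | 2.00 | 5.3 | 95.2 |
| theta | 5.00 | 32.5 | 66.9 |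
| theta | 12.0 | 76.4 | 24.2 |
| alpha | 3.00 | 28.0 | 73.4 |
| alpha | 6.00 | 67.2 | 32.5 |
| alpha | 10.0 | 84.8 | 15.2 |
| alpha | 12.0 | 87.8 | 13.0 |

(each reading ± 0.5 percentage points)

- whether the average number of monomer units in a chain (chains begun, living or dead) reaches 80 by 10 d (yes / no)
- average number of monomer units in a chain (chains begun, living or dead) at 10 d

- the average divides the monomer in chains by the number of chains begun, living and dead together
- the earlier runs do not show the number of chains; that part of a forecast is a guess

Suppose each impurity removes one active centre. Then the chains a flask can carry are its margin, the pre-initiator charged minus the impurity charged0.0440 mM. That is 0.0440 mM for this flask, 0.0940 mM for theta and 0.184 mM for alpha.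

You can test this in two ways. With a steady chain count the fall of free monomer goes at a rate proportional to the margin, but it need not run to zero. Theta's log slope from 5.00 d to 12.0 d is 0.145 d⁻¹ and alpha's from 3.00 d to 6.00 d is 0.272 d⁻¹, a ratio of 1.88 against 1.96 for the margins; the charges give 1.53. These plain slopes are rough measures: alpha's drops to 0.0782 d⁻¹ between 10.0 d and 12.0 d, so I read a floor, with only the excess over it pseudo-first-order if the chain count holds. The second way ignores the impurity charge and extends these two rates to zero, which puts the loss at 66.5 µM and this flask's margin at 0.0535 mM. The two ways part here, but the second hangs on a difference of slopes from different windows, so I keep the subtraction.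

Scaling theta's plain slope by margin gives this flask, roughly, 0.0680 d⁻¹. With theta's delay of 2.23 d, my reckoning reaches 41.0% conversion at 10 d, and so a length of 93.2.

The forecast says yes with 85, lower than my figure, and warns: “The chain count is a guess”.

    free monomer + initiator → living end + monomer in chains (k = 23.0 M⁻¹ h⁻¹)
    free monomer + living end → monomer in chains + living end, rate k2*[living end]*[free monomer] (k = 100 M⁻¹ h⁻¹)
    monomer in chains + living end → free monomer + living end, rate k3*[living end] as long as [monomer in chains] is above zero (k = 0.110 h⁻¹)
    initiator + impurity → spent initiator (k = 27000 M⁻¹ h⁻¹)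
    pre-initiator ⇌ initiator (K = 2.60, k = 0.0200 h⁻¹)

The flask answers yes, with 102 at 10 d. At the charges of this flask an initiator meets impurity at 2.05 h⁻¹ and free monomer at 0.230 h⁻¹, which is 8.92 times faster. At 10.0 d the spent initiator stands at 7.57 × 10⁻⁵ M and the living end at 4.29 × 10⁻⁵ M, close to the margin of 0.0440 mM, and the 4.39 mM of monomer in chains divided among those ends gives 102 units each.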